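**Retrosynthetic overview**
- The strategy rests on ring A (C4a, C5, C6, C7, C8, C8a), a hexasubstituted benzene. Its neighbouring C6/C7 methoxyls lie between para-related oxygens at C5 and C8, which is the four-carbon pattern of dimethyl squarate fused onto the C4a=C8a enol ether of ring C.
- Ring A and the C8–C8a bond come from thermal ring expansion of a 4-hydroxy-2,3-dimethoxycyclobutenone that carries ring C on its carbinol carbon. The C4a–C5 bond comes from adding a C5-lithiated, C4-ketal-masked dihydropyranone to dimethyl squarate.
- Ring C and the C2 (S) centre come from a catalytic asymmetric hetero-Diels–Alder reaction of 2-(benzyloxy)-6-methoxybenzaldehyde with the silyloxydiene; ring B is bought with the aldehyde.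
- Ring order: B (purchased), then C (step 2), then A (step 6). End game: ketal hydrolysis, methylation of the unchelated C8 hydroxyl, hydrogenolysis.

Key step: step 6

Remark on the chemistry: (S)-BINOL is assumed to direct the diene to the Si face of the aldehyde, as titanium–BINOL catalysts do with benzaldehyde; if this hindered aldehyde shows the opposite sense, (R)-BINOL is used. The carbinol carbon of the squarate adduct forms as an unseparated mixture of epimers.

**Step 1**
Reactants: 1 2-hydroxy-6-methoxybenzaldehyde
Product: 2 2-(benzyloxy)-6-methoxybenzaldehyde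
Conditions: BnBr, K2CO3, DMF, rt
Reagents that add atoms: benzyl bromide, BrCc1ccccc1
Why: Williamson ether synthesis on the only acidic site masks the ring B phenol as a benzyl ether that should survive Lewis acid, organolithium and heat and is removed by hydrogenolysis at the end.

**Step 2**
Reactants: 2 2-(benzyloxy)-6-methoxybenzaldehyde; 3 trans-1-methoxy-3-(trimethylsilyloxy)buta-1,3-diene
Product: 5 (S)-2-[2-(benzyloxy)-6-methoxyphenyl]-2,3-dihydro-4H-pyran-4-one, via silylated Mukaiyama aldol adduct 4 (not isolated)
Conditions: Ti(OiPr)4 (10 mol%), (S)-BINOL (20 mol%), 4 Å MS, toluene, 0 °C to rt; then TFA (cat.), CH2Cl2, 0 °C, short contact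
Reagents that add atoms: none
Why: The titanium–BINOL-catalysed Mukaiyama aldol addition of the diene followed by acid-induced cyclisation with loss of methanol (a formal hetero-Diels–Alder reaction) should give the dihydropyranone, with the chiral titanium complex directing C–C bond formation to the Si face of the aldehyde so that C2 is set as S.

**Step 3**
Reactants: 5 (S)-2-[2-(benzyloxy)-6-methoxyphenyl]-2,3-dihydro-4H-pyran-4-one
Product: 6 (S)-2-[2-(benzyloxy)-6-methoxyphenyl]-5-iodo-2,3-dihydro-4H-pyran-4-one
Conditions: I2, pyridine, CH2Cl2, 0 °C to rt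
Reagents that add atoms: iodine, II
Why: α-Iodination of an enone with I2/pyridine should place iodine at C5, the nucleophilic enol-ether carbon of the vinylogous ester, while unactivated iodine should leave the alkoxyarene of ring B alone.

**Step 4**
Reactants: 6 (S)-2-[2-(benzyloxy)-6-methoxyphenyl]-5-iodo-2,3-dihydro-4H-pyran-4-one
Product: 7 (S)-2-[2-(benzyloxy)-6-methoxyphenyl]-5-iodo-2,3-dihydro-4H-pyran-4-one ethylene ketal [(9S)-9-aryl-6-iodo-1,4,8-trioxaspiro[4.5]dec-6-ene]
Conditions: TMSOCH2CH2OTMS, TMSOTf (cat.), CH2Cl2, −78 to −20 °C; then pyridine; Et3N-treated silica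
Reagents that add atoms: 1,2-bis(trimethylsilyloxy)ethane, C[Si](C)(C)OCCO[Si](C)(C)C
Why: Noyori ketalisation is aprotic and cold, so no acid adds across the enol ether; formation of hexamethyldisiloxane drives the exchange, and the α-iodine raises the electrophilicity of the conjugated carbonyl as in other α-haloenone ketalisations.

**Step 5**
Reactants: 7 (S)-2-[2-(benzyloxy)-6-methoxyphenyl]-5-iodo-2,3-dihydro-4H-pyran-4-one ethylene ketal; 8 dimethyl squarate (3,4-dimethoxycyclobut-3-ene-1,2-dione)
Product: 10 4-hydroxy-2,3-dimethoxy-4-{(S)-2-[2-(benzyloxy)-6-methoxyphenyl]-4,4-(ethylenedioxy)-3,4-dihydro-2H-pyran-5-yl}cyclobut-2-en-1-one (both carbinol epimers), via alkenyllithium 9 (not isolated)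
Conditions: t-BuLi (2 equiv), Et2O, −78 °C, 10 min; cannulated into 8, THF, −78 °C; H2O quench at −78 °C
Reagents that add atoms: none
Why: Iodine–lithium exchange at the sp2 carbon is faster than any other reaction of t-BuLi at −78 °C, and the alkenyllithium (used at once, since β-oxygenated alkenyllithiums can fragment on warming) should add 1,2 to one of the two equivalent carbonyls of the squarate ester, giving carbinol epimers that converge in step 6.

**Step 6**
Reactants: 10 squarate adduct (both carbinol epimers)
Product: 13 (S)-2-[2-(benzyloxy)-6-methoxyphenyl]-5,8-dihydroxy-6,7-dimethoxychroman-4-one ethylene ketal, via dienylketene 11 (not isolated), via cyclohexadienone 12 (not isolated)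
Conditions: toluene (degassed, 0.02 M), 110 °C, argon; concentrated and used directly
Reagents that add atoms: none
Why: Heating opens the cyclobutenone by a thermal 4π conrotatory ring opening in which the carbinol hydroxyl rotates outward and the dihydropyranyl group inward, giving the (Z)-dienylketene 11 with its ketene carbon next to pyran C6, the future C8a. Ring A then closes by a thermal disrotatory 6π electrocyclisation that forms the C8–C8a bond (carbinol carbon becomes C5, ketene carbon becomes C8), and the resulting 2,4-cyclohexadienone 12 loses its C8a hydrogen to oxygen by tautomerisation to give the aromatic 5,8-hydroquinone 13. The closest known reaction type is the Moore rearrangement of 4-alkenyl- and 4-heteroaryl-4-hydroxycyclobutenones made from squarate esters, which run at about this temperature. No lasting stereocentre is made: both carbinol epimers give the same ketene, the sp3 C8a of 12 is erased on aromatisation, and C2 is remote from the reacting π system and should not epimerise under neutral, reagent-free conditions. The step needs torquoselectivity, secured by the strong outward preference of the oxygen donor on the breaking bond, and regioselectivity, fixed because the squarate carbon is bonded to pyran C5 so that the only terminus in reach is C6–H. Exclusion of air and acid should keep the hydroquinone from oxidising to the quinone and the ketal from ionising.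

**Step 7**
Reactants: 13 (S)-2-[2-(benzyloxy)-6-methoxyphenyl]-5,8-dihydroxy-6,7-dimethoxychroman-4-one ethylene ketal
Product: 14 (S)-2-[2-(benzyloxy)-6-methoxyphenyl]-5,8-dihydroxy-6,7-dimethoxychroman-4-one
Conditions: PPTS (cat.), acetone/H2O (degassed), rt, argon
Reagents that add atoms: water, O
Why: Acid-catalysed ketal hydrolysis should be very fast here because the ketal carbon is benzylic to an arene with ortho and para oxygen donors, so acid mild enough to spare the benzylic C2–O1 bond and the benzyl ether suffices.

**Step 8**
Reactants: 14 (S)-2-[2-(benzyloxy)-6-methoxyphenyl]-5,8-dihydroxy-6,7-dimethoxychroman-4-one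
Product: 15 (S)-2-[2-(benzyloxy)-6-methoxyphenyl]-5-hydroxy-6,7,8-trimethoxychroman-4-one
Conditions: TMSCHN2, iPr2NEt, MeCN/MeOH (9:1), 0 °C to rt, argon
Reagents that add atoms: trimethylsilyldiazomethane, C[Si](C)(C)C=[N+]=[N-]
Why: O-Methylation of a phenol with trimethylsilyldiazomethane should touch only the free C8 hydroxyl, because the C5 hydroxyl is held in a hydrogen bond to the C4 carbonyl, and the near-neutral conditions avoid base-induced opening to the chalcone that would racemise C2.

**Step 9**
Reactants: 15 (S)-2-[2-(benzyloxy)-6-methoxyphenyl]-5-hydroxy-6,7,8-trimethoxychroman-4-one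
Product: 16 (S)-5-hydroxy-2-(2-hydroxy-6-methoxyphenyl)-6,7,8-trimethoxychroman-4-one
Conditions: H2 (1 atm), Pd/C, EtOAc, rt
Reagents that add atoms: none
Why: Catalytic hydrogenolysis of the benzyl aryl ether over Pd/C should free the ring B phenol well before the aryl ketone or the cyclic benzylic ether of the flavanone reacts, and C2 is not touched.

**Compound list**
1 | 2-hydroxy-6-methoxybenzaldehyde | COc1cccc(O)c1C=O | starting material
2 | 2-(benzyloxy)-6-methoxybenzaldehyde | COc1cccc(OCc2ccccc2)c1C=O | intermediate
3 | trans-1-methoxy-3-(trimethylsilyloxy)buta-1,3-diene | CO/C=C/C(=C)O[Si](C)(C)C | starting material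
4 | (S,E)-5-[2-(benzyloxy)-6-methoxyphenyl]-1-methoxy-5-(trimethylsilyloxy)pent-1-en-3-one (not isolated) | COc1cccc(OCc2ccccc2)c1[C@@H](O[Si](C)(C)C)CC(=O)/C=C/OC | intermediate
5 | (S)-2-[2-(benzyloxy)-6-methoxyphenyl]-2,3-dihydro-4H-pyran-4-one | COc1cccc(OCc2ccccc2)c1[C@@H]1CC(=O)C=CO1 | intermediate
6 | (S)-2-[2-(benzyloxy)-6-methoxyphenyl]-5-iodo-2,3-dihydro-4H-pyran-4-one | COc1cccc(OCc2ccccc2)c1[C@@H]1CC(=O)C(I)=CO1 | intermediate
7 | (S)-2-[2-(benzyloxy)-6-methoxyphenyl]-5-iodo-2,3-dihydro-4H-pyran-4-one ethylene ketal | COc1cccc(OCc2ccccc2)c1[C@@H]1CC2(OCCO2)C(I)=CO1 | intermediate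
8 | dimethyl squarate | COC1=C(OC)C(=O)C1=O | starting material
9 | C5-lithiated dihydropyranone ethylene ketal (not isolated) | COc1cccc(OCc2ccccc2)c1[C@@H]1CC2(OCCO2)C([Li])=CO1 | intermediate
10 | squarate adduct, 4-hydroxy-2,3-dimethoxy-4-(ketal-masked dihydropyran-5-yl)cyclobut-2-en-1-one, both carbinol epimers | COc1cccc(OCc2ccccc2)c1[C@@H]1CC3(OCCO3)C(C4(O)C(OC)=C(OC)C4=O)=CO1 | intermediate
11 | (Z)-4-hydroxy-2,3-dimethoxy-4-(ketal-masked dihydropyran-5-yl)buta-1,3-dien-1-one, the dienylketene (not isolated) | COc1cccc(OCc2ccccc2)c1[C@@H]1CC3(OCCO3)C(=CO1)/C(O)=C(OC)\C(OC)=C=O | intermediate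
12 | 5-hydroxy-6,7-dimethoxy-8-oxo-8,8a-dihydro chromane ketal, the cyclohexadienone (not isolated, C8a unspecified) | COc1cccc(OCc2ccccc2)c1[C@@H]1CC3(OCCO3)C2=C(O)C(OC)=C(OC)C(=O)C2O1 | intermediate
13 | (S)-2-[2-(benzyloxy)-6-methoxyphenyl]-5,8-dihydroxy-6,7-dimethoxychroman-4-one ethylene ketal | COc1cccc(OCc2ccccc2)c1[C@@H]1CC3(OCCO3)c2c(O)c(OC)c(OC)c(O)c2O1 | intermediate
14 | (S)-2-[2-(benzyloxy)-6-methoxyphenyl]-5,8-dihydroxy-6,7-dimethoxychroman-4-one | COc1cccc(OCc2ccccc2)c1[C@@H]1CC(=O)c2c(O)c(OC)c(OC)c(O)c2O1 | intermediate
15 | (S)-2-[2-(benzyloxy)-6-methoxyphenyl]-5-hydroxy-6,7,8-trimethoxychroman-4-one | COc1cccc(OCc2ccccc2)c1[C@@H]1CC(=O)c2c(O)c(OC)c(OC)c(OC)c2O1 | intermediate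
16 | (S)-5-hydroxy-2-(2-hydroxy-6-methoxyphenyl)-6,7,8-trimethoxychroman-4-one | COc1cccc(O)c1[C@@H]1CC(=O)c2c(O)c(OC)c(OC)c(OC)c2O1 | target

**Step count and risks**
Total steps: 9. Longest linear sequence: 9 steps (1 to 16); the diene 3 and dimethyl squarate 8 are bought.

Steps most likely to fail:

1. Step 4 (ketalisation). The vinylogous ester carbonyl is a weak electrophile, so the exchange may stall. The O-silylated pyranone may also ionise at the benzylic C2–O1 bond and erode the enantiomeric purity, and the very acid-labile ketal may hydrolyse during isolation.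
 Fallback, setting out from 6 and returning at 14: the ketone is left unmasked. Iodide 6 is treated with iPrMgCl·LiCl (THF, −40 °C). Iodine–magnesium exchange at an sp2 carbon next to a carbonyl group is fast, and a covalent alkenylmagnesium should tolerate the weakly electrophilic vinylogous ester carbonyl at this temperature, as is known for α-magnesiated β-oxygenated unsaturated lactones. The resulting chloromagnesium reagent F1 is added to 8 at −78 °C to give the keto adduct F2. Heating F2 in degassed toluene at 110 °C should bring about the same ring expansion and give 14 directly, without the hydrolysis step.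

2. Step 5 (exchange and addition). The lithiated enol ether has lithium anti to the ring oxygen and may fragment by β-elimination to a ring-opened alkynyl alkoxide before it is trapped; over-addition to the squarate is a lesser concern.
 Fallback, setting out from 7 and returning at 10: the carbanion is changed from an alkenyllithium to a magnesium ate species. Iodide 7 is exchanged with n-Bu3MgLi (THF, −78 °C) to give the lithium alkenyl(dibutyl)magnesate F3, whose covalent carbon–magnesium bond should suppress the elimination. F3 is added to 8 at −78 °C, where such ate complexes are expected to transfer the sp2 group to a carbonyl in preference to butyl, and aqueous quench gives 10.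

3. Step 6 (ring expansion). The ketene may be trapped by the free carbinol hydroxyl as a butenolide if the alkenyl group rotates outward, the electron-rich hydroquinone may oxidise to the quinone on handling, and the ketal may be lost at 110 °C in the presence of the phenolic product.
 Fallback, setting out from 7 (through 9) and returning at 15: the lithium alkoxide formed in step 5 is not quenched with water but trapped with chloromethyl methyl ether (−78 to 0 °C) to give the methoxymethyl ether F4. Thermolysis of F4 (toluene, 110 °C) cannot form a butenolide and should give the air-stable monoprotected hydroquinone ketal F5, with the protected oxygen at C5 and the free hydroxyl at C8. Methylation (MeI, K2CO3, DMF) gives the 8-O-methyl ether F6 without risk to C2, since no ketone is present. Aqueous HCl in THF/MeOH at rt then removes the ketal and the C5 acetal together to give 15. This variant distinguishes O5 from O8 by their origin, so it does not depend on the selective methylation of step 8.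

**Further compounds**
F1 | step 4 | [(S)-2-[2-(benzyloxy)-6-methoxyphenyl]-4-oxo-3,4-dihydro-2H-pyran-5-yl]magnesium chloride | COc1cccc(OCc2ccccc2)c1[C@@H]1CC(=O)C([Mg]Cl)=CO1
F2 | step 4 | 4-hydroxy-2,3-dimethoxy-4-{(S)-2-[2-(benzyloxy)-6-methoxyphenyl]-4-oxo-3,4-dihydro-2H-pyran-5-yl}cyclobut-2-en-1-one | COc1cccc(OCc2ccccc2)c1[C@@H]1CC(=O)C(C2(O)C(OC)=C(OC)C2=O)=CO1
F3 | step 5 | lithium dibutyl[(S)-ketal-masked dihydropyran-5-yl]magnesate | COc1cccc(OCc2ccccc2)c1[C@@H]1CC2(OCCO2)C([Mg-](CCCC)CCCC)=CO1.[Li+]
F4 | step 6 | 4-(methoxymethoxy)-2,3-dimethoxy-4-(ketal-masked dihydropyran-5-yl)cyclobut-2-en-1-one | COc1cccc(OCc2ccccc2)c1[C@@H]1CC3(OCCO3)C(C4(OCOC)C(OC)=C(OC)C4=O)=CO1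
F5 | step 6 | (S)-2-[2-(benzyloxy)-6-methoxyphenyl]-8-hydroxy-6,7-dimethoxy-5-(methoxymethoxy)chroman-4-one ethylene ketal | COc1cccc(OCc2ccccc2)c1[C@@H]1CC3(OCCO3)c2c(OCOC)c(OC)c(OC)c(O)c2O1
F6 | step 6 | (S)-2-[2-(benzyloxy)-6-methoxyphenyl]-6,7,8-trimethoxy-5-(methoxymethoxy)chroman-4-one ethylene ketal | COc1cccc(OCc2ccccc2)c1[C@@H]1CC3(OCCO3)c2c(OCOC)c(OC)c(OC)c(OC)c2O1
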